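**Retrosynthetic overview**

1. The last bond made is the one between the dienone C2 and the isoindolinone C3. It comes from an enantioselective Mannich-type amidoalkylation of the free cyclic vinylogous acid with an N-acyl imine, under a chiral phosphoric acid.
2. The cyclohexadienone is numbered C1 (C=O), C2, C3 (C–OH), C4 (=CH), C5 (C–CH3), C6 (quaternary, two prenyl groups). It is closed by forming C3–C4: an α-oxoketene spanning C1–C2–C3 is attacked by the terminus of an allylsilane.
3. Enabling feature: the 1,3-dioxygenated C1–C2–C3 triad is an α-oxoketene at the correct oxidation level, and C4=C5(CH3) is a 2-substituted allyl unit on the quaternary C6. A CH2SiMe3 group in place of the C5 methyl makes C4 far more nucleophilic than the two prenyl alkenes, and it ends as the C5 methyl group.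
4. C6 is made first by double prenylation of methyl acetoacetate. The ketone then becomes the allylsilane (enol triflate, cross-coupling) and the ester becomes the ketene precursor (acid, acyl Meldrum's acid).
5. Order of ring formation: cyclohexadienone (step 6), isoindolinone (step 8, from 3-methoxybenzonitrile), then union of the two rings (step 9).

Key step: step 6

Assumption: the dienone is treated in the drawn 3-hydroxy-2,4-dien-1-one tautomer (the enol tautomers interconvert); the single stereocentre, C3 of the isoindolinone, is R (CIP order N > dienone carbon > aryl carbon > H).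

Step 1
Reactants: 1 methyl acetoacetate (methyl 3-oxobutanoate); 2 prenyl bromide (1-bromo-3-methylbut-2-ene)
Product: 4 methyl 2-acetyl-5-methyl-2-(3-methylbut-2-en-1-yl)hex-4-enoate, via mono-prenylated keto ester 3 (not isolated)
Conditions: NaH (2.2 equiv), 2 (2.3 equiv), THF/DMF, 0 °C to rt
Reagents that add atoms: none
Why: Double C-alkylation of the β-keto ester enolate by the primary allylic bromide (acetoacetic ester alkylation, SN2) should install both prenyl groups on the carbon that becomes the quaternary C6; no stereocentre is formed.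

Step 2
Reactants: 4 methyl 2-acetyl-5-methyl-2-(3-methylbut-2-en-1-yl)hex-4-enoate
Product: 6 methyl 5-methyl-2-(3-methylbut-2-en-1-yl)-2-{1-[(trifluoromethanesulfonyl)oxy]ethenyl}hex-4-enoate, via potassium enolate 5 (not isolated)
Conditions: KN(SiMe3)2, THF, –78 °C; PhNTf2, –78 to 0 °C; aq. NH4Cl
Reagents that add atoms: N-phenylbis(trifluoromethanesulfonimide), O=S(=O)(N(c1ccccc1)S(=O)(=O)C(F)(F)F)C(F)(F)F
Why: Only the acetyl methyl group of 4 can be enolised, so kinetic deprotonation and O-sulfonylation of the enolate (enol triflate formation) should give the 1,1-disubstituted vinyl triflate without regiochemical ambiguity.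

Step 3
Reactants: 6 methyl 5-methyl-2-(3-methylbut-2-en-1-yl)-2-{1-[(trifluoromethanesulfonyl)oxy]ethenyl}hex-4-enoate
Product: 7 methyl 5-methyl-2-(3-methylbut-2-en-1-yl)-2-[3-(trimethylsilyl)prop-1-en-2-yl]hex-4-enoate
Conditions: Me3SiCH2MgCl, Pd(PPh3)4 (5 mol%), THF, 0 °C to rt
Reagents that add atoms: (trimethylsilyl)methylmagnesium chloride, C[Si](C)(C)C[Mg]Cl
Why: Kumada–Corriu cross-coupling of a vinyl triflate with the (trimethylsilyl)methyl Grignard reagent under zerovalent palladium catalysis is the standard route to 2-substituted allylsilanes, and the hindered α-quaternary ester and the prenyl alkenes should be inert.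

Step 4
Reactants: 7 methyl 5-methyl-2-(3-methylbut-2-en-1-yl)-2-[3-(trimethylsilyl)prop-1-en-2-yl]hex-4-enoate
Product: 8 5-methyl-2-(3-methylbut-2-en-1-yl)-2-[3-(trimethylsilyl)prop-1-en-2-yl]hex-4-enoic acid
Conditions: KOH (10 equiv), MeOH/H2O, 70 °C; then 1 M HCl to pH 3, 0 °C
Reagents that add atoms: potassium hydroxide, [K+].[OH-]
Why: Saponification of the hindered methyl ester needs forcing base, which the allylsilane and the isolated alkenes should tolerate, and brief cold dilute acid in the work-up should not protodesilylate.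

Step 5
Reactants: 8 5-methyl-2-(3-methylbut-2-en-1-yl)-2-[3-(trimethylsilyl)prop-1-en-2-yl]hex-4-enoic acid
Product: 10 5-{1-hydroxy-5-methyl-2-(3-methylbut-2-en-1-yl)-2-[3-(trimethylsilyl)prop-1-en-2-yl]hex-4-en-1-ylidene}-2,2-dimethyl-1,3-dioxane-4,6-dione, via acid chloride 9 (not isolated)
Conditions: 1-chloro-N,N,2-trimethylprop-1-en-1-amine (Ghosez's reagent), CH2Cl2, 0 °C to rt; Meldrum's acid, DMAP (2.2 equiv), CH2Cl2, 0 °C to rt; cold 0.5 M HCl wash
Reagents that add atoms: Meldrum's acid (2,2-dimethyl-1,3-dioxane-4,6-dione), CC1(C)OC(=O)CC(=O)O1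
Why: Ghosez's reagent forms the acid chloride under neutral conditions (no HCl to attack the allylsilane), and C-acylation of Meldrum's acid by an acid chloride with DMAP is the standard preparation of 5-acyl Meldrum's acids, which are latent α-oxoketenes.

Step 6
Reactants: 10 5-{1-hydroxy-5-methyl-2-(3-methylbut-2-en-1-yl)-2-[3-(trimethylsilyl)prop-1-en-2-yl]hex-4-en-1-ylidene}-2,2-dimethyl-1,3-dioxane-4,6-dione
Product: 14 3-hydroxy-5-methyl-6,6-bis(3-methylbut-2-en-1-yl)cyclohexa-2,4-dien-1-one, via α-oxoketene 11 (not isolated), via silyl enol ether 12 (not isolated), via exocyclic alkene tautomer 13 (not isolated)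
Conditions: slow addition to PhMe (final 2 mM), 100 °C, N2 sweep; then Et3N (0.2 equiv), THF/H2O, rt; aq. citric acid
Reagents that add atoms: none
Why: Proposed new method: thermal fragmentation of the acyl Meldrum's acid (loss of acetone and CO2, a known ketene source) should give α-oxoketene 11, whose electrophilic ketene carbon (the future C3) is attacked by the terminal CH2 of the 2-(silylmethyl)allyl unit (the future C4) with a β-silyl-stabilised positive charge developing at C5; transfer of the silyl group to the enolate oxygen gives silyl enol ether 12, and hydrolysis followed by amine-mediated tautomerisation of the exocyclic alkene into conjugation gives 14. The closest known reaction types are the Lewis acid-mediated intramolecular acylation of allylsilanes by acid chlorides (Hosomi–Sakurai type), the intramolecular carbonyl-ene cyclisation of 2-substituted allyl units onto aldehydes, and the routine trapping of ketenes from acyl Meldrum's acids by heteroatom nucleophiles; the union of an α-oxoketene with an allylsilane carbon is the unprecedented element. The six-membered ring is closed in a 6-endo-trig sense at the allylsilane (both alkene carbons become ring atoms), with the ketene C=O exocyclic to the new ring. No stereocentre is formed. The step needs chemoselectivity for the allylsilane terminus over the two prenyl alkenes (which could react in a citronellal-like ene cyclisation) and over ketene dimerisation: the β-silicon effect makes C4 by far the most nucleophilic alkene carbon, the alternative cycloaddition modes of the allylsilane alkene would give strained bicyclo[2.2.0] or bridged products, and high dilution disfavours dimerisation. All plausible fates of the zwitterion (silyl transfer to oxygen, loss of the silyl group, loss of a proton) should converge on 14 after the hydrolytic work-up.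

Step 7
Reactants: 15 3-methoxybenzonitrile
Product: 17 2-formyl-3-methoxybenzonitrile, via aryllithium 16 (not isolated)
Conditions: lithium 2,2,6,6-tetramethylpiperidide, THF, –78 °C; DMF, –78 to 0 °C; aq. NH4Cl
Reagents that add atoms: N,N-dimethylformamide, CN(C)C=O
Why: Directed ortho-metalation should occur at the C–H flanked by the nitrile and the methoxy group (the most acidic site; the hindered amide base does not add to the nitrile at –78 °C), and formylation of the aryllithium with DMF gives the 1,2,3-trisubstituted aldehyde.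

Step 8
Reactants: 17 2-formyl-3-methoxybenzonitrile
Product: 19 rac-3,4-dimethoxy-2,3-dihydro-1H-isoindol-1-one, via cyclic imidate 18 (not isolated)
Conditions: MeOH, K2CO3 (10 mol%), rt
Reagents that add atoms: methanol, CO
Why: Base-catalysed tandem hemiacetal formation, addition of the alkoxide to the neighbouring nitrile and rearrangement of the cyclic imidate to the lactam is the known route from 2-formylbenzonitriles to 3-alkoxyisoindolin-1-ones; the stereocentre forms as the racemate and is erased in step 9.

Step 9
Reactants: 14 3-hydroxy-5-methyl-6,6-bis(3-methylbut-2-en-1-yl)cyclohexa-2,4-dien-1-one; 19 rac-3,4-dimethoxy-2,3-dihydro-1H-isoindol-1-one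
Product: 21 (3R)-3-[2-hydroxy-4-methyl-5,5-bis(3-methylbut-2-en-1-yl)-6-oxocyclohexa-1,3-dien-1-yl]-4-methoxy-2,3-dihydro-1H-isoindol-1-one (the target), via N-acyl imine 20 (not isolated)
Conditions: 3,3'-bis(2,4,6-triisopropylphenyl)-1,1'-binaphthalene-2,2'-diyl hydrogen phosphate (10 mol%, one enantiomer, chosen for the 3R product), 5 Å molecular sieves, PhMe, –20 °C
Reagents that add atoms: none
Why: In this chiral phosphoric acid-catalysed enantioselective Mannich-type amidoalkylation the acid eliminates methanol from 19 to give N-acyl imine 20 and holds it and the enol of 14 in a hydrogen-bonded ion pair, so that C2 of the vinylogous acid adds to one face of the C=N bond under control of the 3,3'-aryl groups of the catalyst (the sense of induction is to be confirmed; both catalyst antipodes are equally available).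

**Compound list**

1 | methyl acetoacetate (methyl 3-oxobutanoate) | COC(=O)CC(C)=O | starting material
2 | prenyl bromide (1-bromo-3-methylbut-2-ene) | CC(C)=CCBr | starting material
3 | methyl 2-acetyl-5-methylhex-4-enoate (racemic, not isolated) | COC(=O)C(CC=C(C)C)C(C)=O | intermediate
4 | methyl 2-acetyl-5-methyl-2-(3-methylbut-2-en-1-yl)hex-4-enoate | COC(=O)C(CC=C(C)C)(CC=C(C)C)C(C)=O | intermediate
5 | potassium enolate of 4 (not isolated) | [K+].[O-]C(=C)C(CC=C(C)C)(CC=C(C)C)C(=O)OC | intermediate
6 | methyl 5-methyl-2-(3-methylbut-2-en-1-yl)-2-{1-[(trifluoromethanesulfonyl)oxy]ethenyl}hex-4-enoate | COC(=O)C(CC=C(C)C)(CC=C(C)C)C(=C)OS(=O)(=O)C(F)(F)F | intermediate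
7 | methyl 5-methyl-2-(3-methylbut-2-en-1-yl)-2-[3-(trimethylsilyl)prop-1-en-2-yl]hex-4-enoate | COC(=O)C(CC=C(C)C)(CC=C(C)C)C(=C)C[Si](C)(C)C | intermediate
8 | 5-methyl-2-(3-methylbut-2-en-1-yl)-2-[3-(trimethylsilyl)prop-1-en-2-yl]hex-4-enoic acid | OC(=O)C(CC=C(C)C)(CC=C(C)C)C(=C)C[Si](C)(C)C | intermediate
9 | 5-methyl-2-(3-methylbut-2-en-1-yl)-2-[3-(trimethylsilyl)prop-1-en-2-yl]hex-4-enoyl chloride (not isolated) | ClC(=O)C(CC=C(C)C)(CC=C(C)C)C(=C)C[Si](C)(C)C | intermediate
10 | 5-{1-hydroxy-5-methyl-2-(3-methylbut-2-en-1-yl)-2-[3-(trimethylsilyl)prop-1-en-2-yl]hex-4-en-1-ylidene}-2,2-dimethyl-1,3-dioxane-4,6-dione | CC1(C)OC(=O)C(=C(O)C(CC=C(C)C)(CC=C(C)C)C(=C)C[Si](C)(C)C)C(=O)O1 | intermediate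
11 | 7-methyl-4-(3-methylbut-2-en-1-yl)-4-[3-(trimethylsilyl)prop-1-en-2-yl]octa-1,6-diene-1,3-dione (α-oxoketene, not isolated) | O=C=CC(=O)C(CC=C(C)C)(CC=C(C)C)C(=C)C[Si](C)(C)C | intermediate
12 | 5-methylidene-6,6-bis(3-methylbut-2-en-1-yl)-3-[(trimethylsilyl)oxy]cyclohex-2-en-1-one (not isolated) | C=C1CC(O[Si](C)(C)C)=CC(=O)C1(CC=C(C)C)CC=C(C)C | intermediate
13 | 3-hydroxy-5-methylidene-6,6-bis(3-methylbut-2-en-1-yl)cyclohex-2-en-1-one (not isolated) | C=C1CC(O)=CC(=O)C1(CC=C(C)C)CC=C(C)C | intermediate
14 | 3-hydroxy-5-methyl-6,6-bis(3-methylbut-2-en-1-yl)cyclohexa-2,4-dien-1-one | CC1=CC(O)=CC(=O)C1(CC=C(C)C)CC=C(C)C | intermediate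
15 | 3-methoxybenzonitrile | COc1cccc(C#N)c1 | starting material
16 | 2-cyano-6-methoxyphenyllithium (not isolated) | [Li]c1c(OC)cccc1C#N | intermediate
17 | 2-formyl-3-methoxybenzonitrile | COc1cccc(C#N)c1C=O | intermediate
18 | 1-imino-3,4-dimethoxy-1,3-dihydro-2-benzofuran (racemic, not isolated) | COC1OC(=N)c2cccc(OC)c12 | intermediate
19 | rac-3,4-dimethoxy-2,3-dihydro-1H-isoindol-1-one | COC1NC(=O)c2cccc(OC)c12 | intermediate
20 | 4-methoxy-1H-isoindol-1-one (N-acyl imine, not isolated) | COc1cccc2c1C=NC2=O | intermediate
21 | (3R)-3-[2-hydroxy-4-methyl-5,5-bis(3-methylbut-2-en-1-yl)-6-oxocyclohexa-1,3-dien-1-yl]-4-methoxy-2,3-dihydro-1H-isoindol-1-one | COc1cccc2c1[C@H](C1=C(O)C=C(C)C(CC=C(C)C)(CC=C(C)C)C1=O)NC2=O | target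

**Step count**

Total steps: 9. Longest linear sequence: 7 (steps 1 to 6, then step 9).

**Steps most likely to fail**

Step 6 (proposed new method). The α-oxoketene may react with a prenyl alkene (ene reaction or [2+2] cycloaddition) or dimerise before the allylsilane terminus attacks, and the 1,5-diene units may undergo Cope rearrangement at the temperature needed. The fallback uses known chemistry without a ring closure; it sets out from prenyl bromide 2 and returns at 14. Commercial 5-methylcyclohexane-1,3-dione (CC1CC(=O)CC(=O)C1) is condensed with 2-methylpropan-1-ol (TsOH, PhMe, water removal) to the vinylogous ester 5-methyl-3-(2-methylpropoxy)cyclohex-2-en-1-one F1. Stork–Danheiser alkylation (LiN(iPr)2, THF, –78 °C, then 2) should give 5-methyl-6-(3-methylbut-2-en-1-yl)-3-(2-methylpropoxy)cyclohex-2-en-1-one F2. A second kinetic enolisation at the same carbon and alkylation with 2 should give 5-methyl-6,6-bis(3-methylbut-2-en-1-yl)-3-(2-methylpropoxy)cyclohex-2-en-1-one F3. Hydrolysis with aqueous NaOH in dioxane gives 5-methyl-4,4-bis(3-methylbut-2-en-1-yl)cyclohexane-1,3-dione F4. Double silylation (Me3SiOTf, Et3N, CH2Cl2) gives 5-methyl-6,6-bis(3-methylbut-2-en-1-yl)-1,3-bis[(trimethylsilyl)oxy]cyclohexa-1,3-diene F5. Saegusa–Ito dehydrogenation with Pd(OAc)2 in MeCN gives 3-methyl-4,4-bis(3-methylbut-2-en-1-yl)-5-[(trimethylsilyl)oxy]cyclohexa-2,5-dien-1-one F6, which is hydrolysed on aqueous work-up to 14.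

Step 9. Facial selectivity may be poor, because the acidic nucleophile 14 can promote an uncatalysed background ionisation of 19, and the enantiomeric purity may erode through reversible ionisation of the product. The fallback sets out from 14 and 19 and returns at 21. A racemic amidoalkylation with an achiral acid (diphenyl phosphate, CH2Cl2, rt) is followed by separation of the enantiomers by preparative chromatography on a chiral stationary phase. This gives 21 together with its mirror image, (3S)-3-[2-hydroxy-4-methyl-5,5-bis(3-methylbut-2-en-1-yl)-6-oxocyclohexa-1,3-dien-1-yl]-4-methoxy-2,3-dihydro-1H-isoindol-1-one F7.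

Step 5. C-acylation of Meldrum's acid by the neopentyl-type acid chloride may be slow, with competing O-acylation or decomposition of the acid chloride. The fallback sets out from acid 8 (through the same acid chloride 9) and returns at α-oxoketene 11, and hence at 14. Crossed Claisen condensation of 9 with LiCH2CO2tBu (2.2 equiv, THF, –78 °C) should give tert-butyl 7-methyl-4-(3-methylbut-2-en-1-yl)-3-oxo-4-[3-(trimethylsilyl)prop-1-en-2-yl]oct-6-enoate F8. This β-keto ester loses 2-methylpropan-2-ol in dilute toluene at 110 °C to give the same ketene 11, which then follows step 6.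

**Further compounds**

F1 | step 6 | 5-methyl-3-(2-methylpropoxy)cyclohex-2-en-1-one (racemic) | CC(C)COC1=CC(=O)CC(C)C1
F2 | step 6 | 5-methyl-6-(3-methylbut-2-en-1-yl)-3-(2-methylpropoxy)cyclohex-2-en-1-one (racemic, diastereomer mixture) | CC(C)COC1=CC(=O)C(CC=C(C)C)C(C)C1
F3 | step 6 | 5-methyl-6,6-bis(3-methylbut-2-en-1-yl)-3-(2-methylpropoxy)cyclohex-2-en-1-one (racemic) | CC(C)COC1=CC(=O)C(CC=C(C)C)(CC=C(C)C)C(C)C1
F4 | step 6 | 5-methyl-4,4-bis(3-methylbut-2-en-1-yl)cyclohexane-1,3-dione (racemic) | CC1CC(=O)CC(=O)C1(CC=C(C)C)CC=C(C)C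
F5 | step 6 | 5-methyl-6,6-bis(3-methylbut-2-en-1-yl)-1,3-bis[(trimethylsilyl)oxy]cyclohexa-1,3-diene (racemic) | CC1C=C(O[Si](C)(C)C)C=C(O[Si](C)(C)C)C1(CC=C(C)C)CC=C(C)C
F6 | step 6 | 3-methyl-4,4-bis(3-methylbut-2-en-1-yl)-5-[(trimethylsilyl)oxy]cyclohexa-2,5-dien-1-one | CC1=CC(=O)C=C(O[Si](C)(C)C)C1(CC=C(C)C)CC=C(C)C
F7 | step 9 | (3S)-3-[2-hydroxy-4-methyl-5,5-bis(3-methylbut-2-en-1-yl)-6-oxocyclohexa-1,3-dien-1-yl]-4-methoxy-2,3-dihydro-1H-isoindol-1-one | COc1cccc2c1[C@@H](C1=C(O)C=C(C)C(CC=C(C)C)(CC=C(C)C)C1=O)NC2=O
F8 | step 5 | tert-butyl 7-methyl-4-(3-methylbut-2-en-1-yl)-3-oxo-4-[3-(trimethylsilyl)prop-1-en-2-yl]oct-6-enoate | CC(C)(C)OC(=O)CC(=O)C(CC=C(C)C)(CC=C(C)C)C(=C)C[Si](C)(C)C
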